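**Retrosynthetic overview**

1. Guaiane numbering is used throughout: five-membered ring C1–C5 (C3 carbonyl, C4 methyl); seven-membered ring C1, C5–C10 (C7 bears C11, C8 the oxygen, C10 a methyl). The esters go on last. The C8 carbinol comes from a C8 ketone (hydride anti to C7), C11–OH from an isopropenyl group, and the C7–C11 bond from a 1,6-cuprate addition anti to a C8 silyloxy group.
2. Key disconnection: the cyclopentenone is the ring-expanded form of a cyclobutanone C1–C3–C4–C5. Insertion of the single carbon C2 between C3 and C1 makes the five-membered ring; loss of Cl (C4) and OSiEt3 (C5) then gives the C4=C5 enone.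
3. The cyclobutanone is the [2+2] adduct of chloro(methyl)ketene (C3, C4, CH3) with the C1=C5 silyl enol ether of the seven-membered ring. A methyl cuprate addition to a cyclohepta-2,6-dienone delivers that enol ether regiospecifically, together with C10.
4. Enabling feature: in the five-membered ring the C3 carbonyl lies between an unsubstituted CH2 (C2) and the methyl-bearing C4, and C4=C5 is the enone bond shared with the seven-membered ring. So C2 can be the inserted atom, chlorine on C4 steers the insertion into the C3–C1 bond, and the enol-ether oxygen on C5 controls the [2+2] regiochemistry and later leaves to form C4=C5.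
5. Ring order: seven-membered ring (bought as cyclohepta-1,3-diene; C8 set by catalysis, C10, C1 and C7 relayed from it) → temporary cyclobutanone → five-membered ring last.

Key step: step 7

Remark: C4 in 9, 10 and 13 is formed as an inconsequential mixture of epimers (left undefined in the SMILES); the catalyst antipode that gives (S)-3 is assumed to be chosen in step 2.

**Route**

Step 1
Reactants: 1 cyclohepta-1,3-diene
Product: 2 meso-6,7-dioxabicyclo[3.2.2]non-8-ene
Conditions: O2, tetraphenylporphyrin (cat.), visible light, CH2Cl2, 0 °C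
Reagents that add atoms: dioxygen O=O
Why: [4+2] cycloaddition of singlet oxygen to the cyclic s-cis diene (photooxygenation) should give the bridged endoperoxide, which is meso, so no stereocentre needs control here.

Step 2
Reactants: 2 meso-6,7-dioxabicyclo[3.2.2]non-8-ene
Product: 3 (S)-4-hydroxycyclohept-2-en-1-one
Conditions: chiral cinchona-alkaloid base (5 mol%), CH2Cl2, rt
Reagents that add atoms: none
Why: In this catalytic asymmetric Kornblum–DeLaMare rearrangement the chiral base should remove one of the two enantiotopic bridgehead protons, and O–O cleavage then gives the γ-hydroxy enone, so the C8 carbinol centre is set by the catalyst in a desymmetrisation.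

Step 3
Reactants: 3 (S)-4-hydroxycyclohept-2-en-1-one
Product: 4 (S)-4-(tert-butyldimethylsilyloxy)cyclohept-2-en-1-one
Conditions: TBSCl, imidazole, DMF, 0 °C → rt
Reagents that add atoms: tert-butyldimethylsilyl chloride CC(C)(C)[Si](C)(C)Cl
Why: Standard silylation of a secondary alcohol; the bulky silyl ether is the control element for the two later cuprate additions and leaves the stereocentre untouched.

Step 4
Reactants: 4 (S)-4-(tert-butyldimethylsilyloxy)cyclohept-2-en-1-one
Product: 6 (S)-4-(tert-butyldimethylsilyloxy)cyclohepta-2,6-dien-1-one, via silyl dienol ether 5 (not isolated)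
Conditions: LDA, TMSCl, THF, −78 °C; then Pd(OAc)2, MeCN, rt
Reagents that add atoms: none
Why: Kinetic deprotonation can only occur at the α'-carbon C1 (the other α-carbon is vinylic), and Saegusa–Ito dehydrogenation of the resulting cross-conjugated silyl dienol ether should give the dienone without creating a stereocentre.

Step 5
Reactants: 6 (S)-4-(tert-butyldimethylsilyloxy)cyclohepta-2,6-dien-1-one
Product: 8 (1S,6S)-1-(tert-butyldimethylsilyloxy)-6-methyl-4-(triethylsilyloxy)cyclohepta-2,4-diene, via bromomagnesium enolate 7 (not isolated)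
Conditions: MeMgBr, CuBr·SMe2 (5 mol%), Et3SiCl, HMPA, THF, −78 °C
Reagents that add atoms: methylmagnesium bromide C[Mg]Br; chlorotriethylsilane CC[Si](Cl)(CC)CC
Why: In this copper-catalysed conjugate addition with in situ silylation the methyl group should enter at C10, the enone terminus not flanked by the silyloxy-bearing carbon, from the face anti to the C8 OTBS group (1,3-induction), which sets C10, and silylation fixes the enol ether regiospecifically at C1=C5.

Step 6
Reactants: 8 (1S,6S)-1-(tert-butyldimethylsilyloxy)-6-methyl-4-(triethylsilyloxy)cyclohepta-2,4-diene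
Product: 9 (1R,5R,8S,10S)-8-(tert-butyldimethylsilyloxy)-4-chloro-5-(triethylsilyloxy)-2,11,12,13-tetranorguai-6-en-3-one (cis-fused cyclobutanone with C3 bonded to C1)
Conditions: 2-chloropropanoyl chloride, Et3N (slow addition), hexane, rt; product used crude
Reagents that add atoms: 2-chloropropanoyl chloride CC(Cl)C(Cl)=O
Why: In this ketene–enol ether [2+2] cycloaddition the electrophilic ketene carbonyl carbon (C3) should bond to the nucleophilic enol-ether β-carbon C1 and the CCl(CH3) carbon (C4) to the oxygen-bearing C5, suprafacially on the enol ether (cis fusion) and from the face anti to the adjacent C10 methyl, which sets C1 and C5.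

Step 7
Reactants: 9 (1R,5R,8S,10S)-8-(tert-butyldimethylsilyloxy)-4-chloro-5-(triethylsilyloxy)-2,11,12,13-tetranorguai-6-en-3-one
Product: 10 (1R,5R,8S,10S)-8-(tert-butyldimethylsilyloxy)-4-chloro-5-(triethylsilyloxy)-11,12,13-trinorguai-6-en-3-one
Conditions: CH2N2, Et2O, MeOH (cat.), 0 °C
Reagents that add atoms: diazomethane C=[N+]=[N-]
Why: Diazomethane should add as a carbon nucleophile to the strained, chlorine-activated C3 carbonyl of 9 to give a diazonium betaine, and a ring carbon then shifts from C3 to the new CH2 with loss of N2, so that one carbon (C2) is inserted and the cyclobutanone becomes the cyclopentanone. The closest known reaction type is the regioselective diazomethane ring expansion of α-chlorocyclobutanones used in ketene-based three-carbon annulations (a Tiffeneau–Demjanov-type homologation). The five-membered ring C1–C2–C3–C4–C5 is thus closed not end to end but by enlargement of the four-membered ring C1–C3–C4–C5 through a 1,2-shift of C1. No new stereocentre is created (C2 is CH2); C1 migrates with retention, so its configuration, set in step 6 anti to the C10 methyl, is carried over, and C5 is not touched. The step needs regioselectivity (C1, not C4, must migrate) and a single homologation: the electron-withdrawing chlorine on the fully substituted C4 disfavours its migration, and ring strain plus the α-chlorine make 9 far more reactive towards diazomethane than the product ketone 10 or any other group present.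

Step 8
Reactants: 10 (1R,5R,8S,10S)-8-(tert-butyldimethylsilyloxy)-4-chloro-5-(triethylsilyloxy)-11,12,13-trinorguai-6-en-3-one
Product: 11 (1R,8S,10S)-8-(tert-butyldimethylsilyloxy)-11,12,13-trinorguaia-4,6-dien-3-one
Conditions: Zn dust, AcOH, THF, 0 °C → rt
Reagents that add atoms: none
Why: Zinc should reduce the C4–Cl bond α to the ketone, and the zinc enolate expels the β-silyloxy group on C5 (reductive β-elimination), which removes both activating groups and gives the tetrasubstituted C4=C5 enone without touching C1.

Step 9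
Reactants: 11 (1R,8S,10S)-8-(tert-butyldimethylsilyloxy)-11,12,13-trinorguaia-4,6-dien-3-one
Product: 14 (1R,7R,8S,10S)-8-(tert-butyldimethylsilyloxy)guaia-4,11-dien-3-one, via bromomagnesium dienolate 12 (not isolated), via deconjugated enone 13 (not isolated)
Conditions: isopropenylmagnesium bromide, CuBr·SMe2 (10 mol%), THF, −78 → −40 °C; H2O; then DBU (cat.), CH2Cl2, rt
Reagents that add atoms: isopropenylmagnesium bromide CC(=C)[Mg]Br
Why: Copper-catalysed 1,6-conjugate addition to the linear dienone (the 1,4-position C5 is fully substituted) should occur at C7 anti to the adjacent C8 OTBS group, which sets C7, and base-mediated reconjugation of the α-protonated product gives the tetrasubstituted C4=C5 enone with C1 in its more stable arrangement (C1–C2 trans to the C10 methyl).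

Step 10
Reactants: 14 (1R,7R,8S,10S)-8-(tert-butyldimethylsilyloxy)guaia-4,11-dien-3-one
Product: 15 (1R,7R,8S,10S)-8-hydroxyguaia-4,11-dien-3-one
Conditions: HF·pyridine, THF, 0 °C → rt
Reagents that add atoms: none
Why: Fluoride-mediated cleavage of the secondary silyl ether under buffered, non-basic conditions should leave the enone, the isopropenyl group and the γ-stereocentre C1 unchanged.

Step 11
Reactants: 15 (1R,7R,8S,10S)-8-hydroxyguaia-4,11-dien-3-one
Product: 16 (1R,7R,10S)-guaia-4,11-diene-3,8-dione
Conditions: Dess–Martin periodinane, CH2Cl2, 0 °C; used at once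
Reagents that add atoms: none
Why: Dess–Martin oxidation of the secondary alcohol under near-neutral conditions should give the C8 ketone without moving the β,γ-double bond of the isopropenyl group into conjugation or epimerising C7.

Step 12
Reactants: 16 (1R,7R,10S)-guaia-4,11-diene-3,8-dione
Product: 17 (1R,7R,8R,10S)-8-hydroxyguaia-4,11-dien-3-one
Conditions: L-Selectride (1.05 equiv), THF, −78 °C; H2O
Reagents that add atoms: none
Why: The bulky trialkylborohydride should attack the C8 ketone from the face opposite to the adjacent C7 isopropenyl group and the C10 methyl (as in the reduction of 2-substituted cycloalkanones to cis-alcohols), which sets C8 cis to C7, and the saturated ketone is reduced much faster than the tetrasubstituted enone at −78 °C.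

Step 13
Reactants: 17 (1R,7R,8R,10S)-8-hydroxyguaia-4,11-dien-3-one
Product: 18 (1R,7R,8R,10S)-8-propanoyloxyguaia-4,11-dien-3-one
Conditions: (EtCO)2O, DMAP (cat.), pyridine, 0 °C → rt
Reagents that add atoms: propanoic anhydride CCC(=O)OC(=O)CC
Why: DMAP-catalysed acylation of the only hydroxyl group, with retention at C8.

Step 14
Reactants: 18 (1R,7R,8R,10S)-8-propanoyloxyguaia-4,11-dien-3-one
Product: 19 (1R,7S,8R,10S)-11-hydroxy-8-propanoyloxyguai-4-en-3-one
Conditions: Co(acac)2 (cat.), PhSiH3, O2 (1 atm), THF, rt
Reagents that add atoms: dioxygen O=O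
Why: Mukaiyama hydration (hydrogen-atom transfer to the 1,1-disubstituted alkene, O2 trapping of the tertiary radical, reduction of the peroxide) should give the Markovnikov tertiary alcohol, while the tetrasubstituted electron-poor enone is too hindered to compete; no stereocentre is formed.

Step 15
Reactants: 19 (1R,7S,8R,10S)-11-hydroxy-8-propanoyloxyguai-4-en-3-one
Product: 20 (1R,7S,8R,10S)-11-acetoxy-8-propanoyloxyguai-4-en-3-one
Conditions: Ac2O, DMAP, Et3N, CH2Cl2, 40 °C
Reagents that add atoms: acetic anhydride CC(=O)OC(C)=O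
Why: DMAP-catalysed acetylation of the tertiary alcohol under forcing but non-acidic conditions should give the target without elimination or acyl exchange at C8.

**Compound list**

1 | cyclohepta-1,3-diene | C1=CC=CCCC1 | starting material
2 | meso-6,7-dioxabicyclo[3.2.2]non-8-ene | O1O[C@H]2CCC[C@@H]1C=C2 | intermediate
3 | (S)-4-hydroxycyclohept-2-en-1-one | O[C@H]1CCCC(=O)C=C1 | intermediate
4 | (S)-4-(tert-butyldimethylsilyloxy)cyclohept-2-en-1-one | CC(C)(C)[Si](C)(C)O[C@H]1CCCC(=O)C=C1 | intermediate
5 | silyl dienol ether: (S)-1-(tert-butyldimethylsilyloxy)-4-(trimethylsilyloxy)cyclohepta-2,4-diene | CC(C)(C)[Si](C)(C)O[C@H]1CCC=C(O[Si](C)(C)C)C=C1 | intermediate (not isolated)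
6 | (S)-4-(tert-butyldimethylsilyloxy)cyclohepta-2,6-dien-1-one | CC(C)(C)[Si](C)(C)O[C@H]1CC=CC(=O)C=C1 | intermediate
7 | bromomagnesium enolate: bromomagnesium (4S,6S)-4-(tert-butyldimethylsilyloxy)-6-methylcyclohepta-1(7),2-dien-1-olate | CC(C)(C)[Si](C)(C)O[C@H]1C[C@H](C)C=C(O[Mg]Br)C=C1 | intermediate (not isolated)
8 | (1S,6S)-1-(tert-butyldimethylsilyloxy)-6-methyl-4-(triethylsilyloxy)cyclohepta-2,4-diene (C8 OTBS trans to C10 methyl; enol ether C1=C5) | CC(C)(C)[Si](C)(C)O[C@H]1C[C@H](C)C=C(O[Si](CC)(CC)CC)C=C1 | intermediate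
9 | (1R,5R,8S,10S)-8-(tert-butyldimethylsilyloxy)-4-chloro-5-(triethylsilyloxy)-2,11,12,13-tetranorguai-6-en-3-one (cis-fused cyclobutanone C1–C3–C4–C5; C4 epimers) | CC(C)(C)[Si](C)(C)O[C@H]1C[C@H](C)[C@H]2C(=O)C(C)(Cl)[C@@]2(O[Si](CC)(CC)CC)C=C1 | intermediate
10 | (1R,5R,8S,10S)-8-(tert-butyldimethylsilyloxy)-4-chloro-5-(triethylsilyloxy)-11,12,13-trinorguai-6-en-3-one (C4 epimers) | CC(C)(C)[Si](C)(C)O[C@H]1C[C@H](C)[C@H]2CC(=O)C(C)(Cl)[C@@]2(O[Si](CC)(CC)CC)C=C1 | intermediate
11 | (1R,8S,10S)-8-(tert-butyldimethylsilyloxy)-11,12,13-trinorguaia-4,6-dien-3-one | CC(C)(C)[Si](C)(C)O[C@H]1C[C@H](C)[C@H]2CC(=O)C(C)=C2C=C1 | intermediate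
12 | bromomagnesium dienolate (C3–OMgBr, C3=C4, C5=C6; C7 isopropenyl) | CC(C)(C)[Si](C)(C)O[C@H]1C[C@H](C)[C@H]2CC(O[Mg]Br)=C(C)C2=C[C@@H]1C(C)=C | intermediate (not isolated)
13 | deconjugated enone: (1R,7R,8S,10S)-8-(tert-butyldimethylsilyloxy)guaia-5,11-dien-3-one (C4 epimers) | CC(C)(C)[Si](C)(C)O[C@H]1C[C@H](C)[C@H]2CC(=O)C(C)C2=C[C@@H]1C(C)=C | intermediate (not isolated)
14 | (1R,7R,8S,10S)-8-(tert-butyldimethylsilyloxy)guaia-4,11-dien-3-one | CC(C)(C)[Si](C)(C)O[C@H]1C[C@H](C)[C@H]2CC(=O)C(C)=C2C[C@@H]1C(C)=C | intermediate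
15 | (1R,7R,8S,10S)-8-hydroxyguaia-4,11-dien-3-one | O[C@H]1C[C@H](C)[C@H]2CC(=O)C(C)=C2C[C@@H]1C(C)=C | intermediate
16 | (1R,7R,10S)-guaia-4,11-diene-3,8-dione | O=C1C[C@H](C)[C@H]2CC(=O)C(C)=C2C[C@@H]1C(C)=C | intermediate
17 | (1R,7R,8R,10S)-8-hydroxyguaia-4,11-dien-3-one | O[C@@H]1C[C@H](C)[C@H]2CC(=O)C(C)=C2C[C@@H]1C(C)=C | intermediate
18 | (1R,7R,8R,10S)-8-propanoyloxyguaia-4,11-dien-3-one | CCC(=O)O[C@@H]1C[C@H](C)[C@H]2CC(=O)C(C)=C2C[C@@H]1C(C)=C | intermediate
19 | (1R,7S,8R,10S)-11-hydroxy-8-propanoyloxyguai-4-en-3-one | CCC(=O)O[C@@H]1C[C@H](C)[C@H]2CC(=O)C(C)=C2C[C@@H]1C(C)(C)O | intermediate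
20 | (1R,7S,8R,10S)-11-acetoxy-8-propanoyloxyguai-4-en-3-one | CCC(=O)O[C@@H]1C[C@H](C)[C@H]2CC(=O)C(C)=C2C[C@@H]1C(C)(C)OC(C)=O | target

Total step count: 15. Longest linear sequence: 15 steps.

**Steps most likely to fail**

Step 5. The methyl group may be delivered to the wrong enone terminus (C7, which is activated by the allylic C–O bond, instead of C10) or with incomplete facial selectivity, and the dienone may lose silanol and aromatise to tropone. Fallback: the order of the two conjugate additions is reversed, setting out from 6. Copper-catalysed addition of isopropenylmagnesium bromide to 6 (no silyl chloride, aqueous work-up) should give (5S,6R)-5-(tert-butyldimethylsilyloxy)-6-(prop-1-en-2-yl)cyclohept-2-en-1-one F1. Copper-catalysed addition of MeMgBr with Et3SiCl then gives the triethylsilyl enol ether F2. Chloro(methyl)ketene gives the cyclobutanone F3, diazomethane the chlorocyclopentanone F4, and Zn/AcOH brings the route back at 14; the 1,6-addition of step 9 is then not needed.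

Step 6. The ketene may add to the siloxydiene in a [4+2] sense or polymerise, facial selectivity at C1 may be incomplete, and the β-silyloxy cyclobutanone may ring-open. Fallback: an alkylation–aldol annulation replaces the ring expansion, setting out from 8. MeLi cleaves the silyl enol ether to the lithium enolate F5 (not isolated), which is alkylated with 1-bromobut-2-yne (HMPA) trans to the C10 methyl to give the alkynyl enone F6. Pd(II)- or Au(I)-catalysed, carbonyl-assisted hydration of the alkyne gives the 1,4-diketone F7, and KOH/MeOH aldol condensation comes back to the route at 11.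

Step 12. The hydride may attack the enone carbonyl as well, or may not discriminate the two faces of the C8 ketone well enough. Fallback: inversion instead of oxidation and reduction, setting out from 15 (steps 11 and 12 are skipped). A Mitsunobu reaction (4-nitrobenzoic acid, PPh3, DIAD) should give the inverted ester (1R,7R,8R,10S)-8-(4-nitrobenzoyloxy)guaia-4,11-dien-3-one F8, and methanolysis (K2CO3, MeOH) comes back to the route at 17.

**Further compounds**

F1 | step 5 | (5S,6R)-5-(tert-butyldimethylsilyloxy)-6-(prop-1-en-2-yl)cyclohept-2-en-1-one | CC(C)(C)[Si](C)(C)O[C@H]1CC=CC(=O)C[C@@H]1C(C)=C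
F2 | step 5 | (1S,2R,6S)-1-(tert-butyldimethylsilyloxy)-6-methyl-2-(prop-1-en-2-yl)-4-(triethylsilyloxy)cyclohept-4-ene | CC(C)(C)[Si](C)(C)O[C@H]1C[C@H](C)C=C(O[Si](CC)(CC)CC)C[C@@H]1C(C)=C
F3 | step 5 | (1R,5R,7R,8S,10S)-8-(tert-butyldimethylsilyloxy)-4-chloro-5-(triethylsilyloxy)-2-norguai-11-en-3-one (cis-fused cyclobutanone, C4 epimers) | CC(C)(C)[Si](C)(C)O[C@H]1C[C@H](C)[C@H]2C(=O)C(C)(Cl)[C@@]2(O[Si](CC)(CC)CC)C[C@@H]1C(C)=C
F4 | step 5 | (1R,5R,7R,8S,10S)-8-(tert-butyldimethylsilyloxy)-4-chloro-5-(triethylsilyloxy)guai-11-en-3-one (C4 epimers) | CC(C)(C)[Si](C)(C)O[C@H]1C[C@H](C)[C@H]2CC(=O)C(C)(Cl)[C@@]2(O[Si](CC)(CC)CC)C[C@@H]1C(C)=C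
F5 | step 6 | lithium (4S,6S)-4-(tert-butyldimethylsilyloxy)-6-methylcyclohepta-1(7),2-dien-1-olate | CC(C)(C)[Si](C)(C)O[C@H]1C[C@H](C)C=C(O[Li])C=C1
F6 | step 6 | (4S,6S,7R)-7-(but-2-yn-1-yl)-4-(tert-butyldimethylsilyloxy)-6-methylcyclohept-2-en-1-one | CC(C)(C)[Si](C)(C)O[C@H]1C[C@H](C)[C@@H](CC#CC)C(=O)C=C1
F7 | step 6 | (4S,6S,7R)-4-(tert-butyldimethylsilyloxy)-6-methyl-7-(2-oxobutyl)cyclohept-2-en-1-one | CC(C)(C)[Si](C)(C)O[C@H]1C[C@H](C)[C@@H](CC(=O)CC)C(=O)C=C1
F8 | step 12 | (1R,7R,8R,10S)-8-(4-nitrobenzoyloxy)guaia-4,11-dien-3-one | O=C(O[C@@H]1C[C@H](C)[C@H]2CC(=O)C(C)=C2C[C@@H]1C(C)=C)c1ccc(cc1)[N+](=O)[O-]
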